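If a partner molecule meets substrate it becomes target and can come off again, but if it meets protic impurity we take it as lost for good. The zeta run suggests this: with much impurity its target sinks from 12.4% to 1.0%, while its substrate climbs from 87.3% to 91.2%.

| flask | substrate | partner | protic impurity | remark | time |
|---|---|---|---|---|---|
| eta | 0.020 M | 0.030 M | 0.0080 M | run made earlier |  |
| zeta | 0.020 M | 0.030 M | 0.11 M | run made earlier |  |
| east | 0.020 M | 0.0300 M | 0.0100 M |  | 5.0 min |
| north-east | 0.020 M | 0.0300 M | 0.0200 M |  | 5.0 min |
| south-west | 0.020 M | 0.0300 M | 0.0400 M |  | 5.0 min |
| south | 0.020 M | 0.0300 M | 0.0800 M |  | 5.0 min |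
| west | 0.020 M | 0.0300 M | 0.150 M |  | 5.0 min |

| run | time / min | target / % | substrate / % |
|---|---|---|---|
| eta | 0.417 | 19.1 | 81.8 |
| eta | 0.667 | 24.2 | 75.9 |
| eta | 1.00 | 26.7 | 71.2 |
| eta | 2.00 | 28.9 | 67.2 |
| eta | 3.00 | 27.6 | 67.6 |
| eta | 5.00 | 26.2 | 66.0 |
| zeta | 0.333 | 12.4 | 87.3 |
| zeta | 1.00 | 10.9 | 87.8 |
| zeta | 2.00 | 5.8 | 90.9 |
| zeta | 2.50 | 4.9 | 90.5 |
| zeta | 4.00 | 1.7 | 92.5 |
| zeta | 5.00 | 1.0 | 91.2 |

(standard deviation of a reading: 1 percentage point)

- amount of target at the end, in percent of the substrate charged for east, north-east, south-west, south, west, in this order
- how that number moves from the first to the last of them (rises all the way / falls, then rises / rises, then falls / hardly changes / falls all the way)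

- "hardly changes" means that all values lie within two and a half points (for a concentration: within two and a half percent of the largest)

The eta run is the close neighbour of the east flask: both have the same substrate and partner, and they differ in impurity, 0.0080 M against 0.0100 M. We assume that by the end of eta each impurity molecule has removed one partner, so its free partner is the charge less the impurity less the target, 0.0168 M. Eta ends with 26.2% target beside 66.0% substrate, which gives the holding number, target over substrate per unit of free partner, as the reading 23.7 L mol⁻¹. The field calls this an equilibrium constant.

For the east flask, with eta's target as a first guess, the same assumption gives a lower free partner, 0.0148 M. The holding number then puts target over substrate in east at 0.350. Sharing out the 92.2% that target and substrate hold together at the end of eta, we reckon 23.9% target for east, less than eta's. Further along the row the partner charge stays the same while the impurity charge grows. In south-west it already exceeds the partner charge, so we expect the target to fall at each step, towards what zeta shows.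

The forecast, which holds that “the impurity is destroying the partner”, gives 25%, 21%, 13%, 4.5% and 0.4%, so it falls all the way, and for east it stands above our reckoning.

The flasks give 25.8%, 18.6%, 8.23%, 1.70% and 0.408%: the target falls all the way.

    substrate + partner ⇌ target (K = 23.0 L mol⁻¹, k = 0.350 L mol⁻¹ s⁻¹)
    substrate → side product (k = 2.90 × 10⁻⁴ s⁻¹)
    partner + protic impurity → quenched reagent (k = 0.400 L mol⁻¹ s⁻¹)

In the east flask at 5.00 min, substrate, partner and target relax by their reversible step alone, both ways together, with a half-life of 0.452 min, short against the 5.0 min of the run and against the 27 min half-life that partner has at that moment by passing to quenched reagent. With the free partner that stands in the flask at 5.00 min, the holding number comes to 23.8 L mol⁻¹ in east and 25.1 L mol⁻¹ in north-east, where 33.1% of the partner charge remains.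

The data are simulated with made-up constants; noise was put on by code.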